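The constants used here were chosen freely; the result is computed.

What decides how E divides between X.Q and X.X.Q by 8.0 d, and has the flask stopped by then?

    E ⇌ X, rate k1*(cs1 - [X]) while solid is left; crystals form when [X] > cs1 (cs1 = 19 mM, k1 = 0.0092 /min)
    X + Q → X.Q (k2 = 0.037 /M/min)
    X + X.Q → X.X.Q (k3 = 0.028 /M/min)

E 0.40 M; Q 0.480 M; time 8.0 d

- percentages count the E that a species holds: one X.X.Q counts as two
- solid, in amounts per volume of the solution: E
- at the start none of E is in solution
- what has only dissolved of E counts as not reacted
- the reaction counts as stopped when no species that holds the E changes by six tenths of a point or more over the second half of the time
- run time (flask): 8.0 d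

1. the state of affairs at 8.0 d: stopped, and by what, or still going (for what has run out or reacted, a solid counts together with what of it has only dissolved) (all of E has reacted / Q has run out first / it is still moving)
2. part of the E that has turned into other species by 8.0 d (what has only dissolved does not count)
3. amount of X.Q at 8.0 d, in percent of the E charged
4. amount of X.X.Q at 8.0 d, in percent of the E charged

Take the given numbers by what an error in each costs. The solubility and the dissolving coefficient give E a shortest dissolving time of 1.59 d, charge over full dissolving rate. Dissolved X, with Q as charged, has a half-life of 0.65 h by the step to X.Q, far shorter than that dissolving time, so c(X) can be treated as steady, and an error in those two constants shifts the finishing time rather than the division. Even doubled, that time is 3.18 d, shorter than the 8.0 d allowed, which puts conversion at 100%. Each E takes at most one Q and Q is charged higher than E, so E is the limiting reagent: all of E has reacted.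

The two rate constants act on the same X, so c(X) cancels and their ratio remains. This is the selectivity factor s, the constant of the step to X.X.Q over that of the step to X.Q, 0.757. With u the part of Q left, c(X.Q) is the Q charge times (u^s − u) divided by one minus s, so s and the two charges must be known well. Try an even division of E: that leaves u at 37.5%, and the rule returns 49.8% as X.Q and 50.2% as X.X.Q, which bears the trial out.

The forecast says all of E has reacted, with conversion 100%, X.Q 49.9% and X.X.Q 50.1%, and concludes that “the E divides roughly evenly between the two”.

The flask gives all of E has reacted, with conversion 100%, X.Q 49.8% and X.X.Q 50.2%. At 1.22 d the flask's X has a half-life of 1.0 h by the step to X.Q, far shorter than the 1.22 d by which half of the turnover of the dissolving of E is done, and X is then made 1.00 times as fast as it is used up. With s at 0.757, the flask's 38% of Q left gives 49.8% as X.Q, and a neighbour flask, charged with 0.68 M of E, has 12.3% of Q left, from which the rule gives 23.8% where that neighbour holds 23.8%.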